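**Assumption:** gibberellic acid (GA3, the fermentation-derived plant growth regulator) is taken as the cheap commercial chiral starting material. The target is written GA93 throughout. β is the face of H-5 and the C4 methyl, α the face of the lactone bridge. The allylic iodide of step 2 is drawn as the syn-SN2′ isomer. The route is a paper design and has not been run.

## Retrosynthetic overview

1. GA93 (7) ⇐ anti, 5-exo lactonisation of the C19 acid onto C10 of the syn-1β,10β:2β,3β-diepoxide 6 (gives the γ-lactone, 10α-O and 1β-OH; the 2β,3β-oxirane stays).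
2. 6 ⇐ O–O rearrangement of the 3β,10β-endoperoxide 5 ⇐ [4+2] cycloaddition of singlet oxygen to the ring A 1(10),2-diene diacid 4 (key step).
3. 4 ⇐ zinc-mediated reductive β-elimination of the allylic iodide 3 (an iodolactone) ⇐ mesylate 2 ⇐ gibberellic acid 1.
4. Rings B, C and D and the stereocentres C4, C5, C6, C8, C9 and C13 are bought with 1. Rings formed in the synthesis, in order: endoperoxide ring (cycloaddition) → two oxiranes → γ-lactone.

## Route

**Step 1**
Reactants: 1 gibberellic acid (GA3; 3β,13-dihydroxy-1,16-diene, 19→10α-lactone, 7-CO2H)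
Product: 2 GA3 3-O-methanesulfonate (3β-OMs; all else unchanged)
Conditions: MsCl (2.5 equiv), pyridine, 0 °C → rt; aq. NaHCO3/THF quench, then pH 3
Reagents that add atoms: methanesulfonyl chloride, CS(=O)(=O)Cl
Why: O-sulfonylation of the only secondary alcohol; MsCl in pyridine leaves the tertiary bridgehead 13-OH alone, any mixed anhydride at C7 is hydrolysed in the bicarbonate quench, and no stereocentre is touched.

**Step 2**
Reactants: 2 GA3 3-O-methanesulfonate
Product: 4 ring A diene diacid (ent-13-hydroxy-20-norgibberella-1(10),2,16-triene-7,19-dioic acid; double bonds C1=C10 and C2=C3; 4α-CO2H; 4β-CH3; 5β-H; 6β-CO2H; 9β-H), via 1β-iodo-GA5 3 (not isolated)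
Conditions: NaI (5 equiv), Zn dust (10 equiv), DMF, 50 °C; cold aq. citric acid to pH 4
Reagents that add atoms: sodium iodide, [Na+].[I-] (its iodine is carried only by intermediate 3 and is lost again on the way to 4)
Why: Finkelstein-type syn-SN2′ displacement gives the allylic iodide, which is the iodolactone of the diene acid, and zinc then performs the classical reductive β-elimination of iodolactones (anti 1β-I/10α-O), expelling the C19 carboxylate; the 3α-iodo-1-ene isomer would give the same diene by 1,4-elimination, and C3 and C10 are erased on purpose for re-installation in step 3.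

**Step 3**
Reactants: 4 ring A diene diacid
Product: 7 GA93, via 3β,10β-endoperoxide 5 (not isolated), via 1β,10β:2β,3β-diepoxide 6 (not isolated)
Conditions: O2, hν (white LED), H2TPP (5,10,15,20-tetraphenylporphyrin, 1 mol %), CH2Cl2/acetone 4:1, −30 °C; then Ar purge, Co(TPP) (5 mol %), −30 °C → rt, 12 h
Reagents that add atoms: dioxygen (reacting as singlet oxygen), O=O
Why: [4+2] cycloaddition of singlet oxygen to the s-cis ring A diene should occur on the β face, because ring B holds C6 pseudoequatorial and so forces the 4α-CO2H pseudoaxial over the α face at C3, while C11 flanks the α face at C10 and only H-5β and H-9β stand on the β face (the 1,1-disubstituted 16-ene is far slower); Co(TPP) (divalent cobalt) rearranges the endoperoxide to the syn-diepoxide on that same face, and the C19 acid opens the 1,10-oxirane at tertiary C10 by anti 5-exo attack from the α face, which sets 10α-O and 1β-OH and leaves the 2β,3β-epoxide.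

## Compound list

1 | gibberellic acid (GA3) | C=C1C[C@]23C[C@@]1(O)CC[C@H]2[C@@]12OC(=O)[C@@](C)([C@H]1[C@@H]3C(=O)O)[C@@H](O)C=C2 | starting material
2 | GA3 3-O-methanesulfonate (3β-OMs) | C=C1C[C@]23C[C@@]1(O)CC[C@H]2[C@@]12OC(=O)[C@@](C)([C@H]1[C@@H]3C(=O)O)[C@@H](OS(C)(=O)=O)C=C2 | intermediate
3 | 1β-iodo-GA5 (1β-iodo-2-ene 19→10α-lactone, 13-OH, 7-CO2H) | C=C1C[C@]23C[C@@]1(O)CC[C@H]2[C@@]12OC(=O)[C@@](C)([C@H]1[C@@H]3C(=O)O)C=C[C@H]2I | intermediate
4 | ent-13-hydroxy-20-norgibberella-1(10),2,16-triene-7,19-dioic acid (ring A diene diacid) | C=C1C[C@]23C[C@@]1(O)CC[C@H]2C1=CC=C[C@@](C)(C(=O)O)[C@H]1[C@@H]3C(=O)O | intermediate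
5 | 3β,10β-epidioxy-1-ene diacid (endoperoxide on the β face of ring A) | C=C1C[C@]23C[C@@]1(O)CC[C@H]2[C@]12OO[C@@H](C=C2)[C@@](C)(C(=O)O)[C@H]1[C@@H]3C(=O)O | intermediate
6 | 1β,10β:2β,3β-diepoxy diacid (syn-diepoxide) | C=C1C[C@]23C[C@@]1(O)CC[C@H]2[C@]12O[C@@H]2[C@@H]2O[C@@H]2[C@@](C)(C(=O)O)[C@H]1[C@@H]3C(=O)O | intermediate
7 | GA93 (1β,13-dihydroxy-2β,3β-epoxy 19→10α-lactone 7-acid) | C=C1C[C@]23C[C@@]1(O)CC[C@H]2[C@@]12OC(=O)[C@@](C)([C@H]1[C@@H]3C(=O)O)[C@H]1O[C@H]1[C@H]2O | target

## Step count and risks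

Total step count: 3. Longest linear sequence: 3.

The three steps most likely to fail, most risky first:

**Step 3.** The photooxygenation may give ene products or attack the α face, and the rearrangement may give a hydroxy-enone instead of the diepoxide. The fallback is a stepwise oxygen transfer that sets out from 4 and comes back at 7. Silylation of 4 with N,O-bis(trimethylsilyl)acetamide gives the tris(trimethylsilyl) derivative F1. Aqueous NaHCO3 work-up hydrolyses its two silyl esters and leaves the 13-O-trimethylsilyl diene diacid F2. mCPBA (1.0 equiv, NaHCO3, CH2Cl2, −20 °C) epoxidises the trisubstituted C1=C10 bond from the β face to the transient 1β,10β-epoxide F3, which lactonises at C10 to 13-O-trimethylsilyl-1β-hydroxy-GA5 F4. VO(acac)2/t-BuOOH (CH2Cl2, 0 °C) then delivers oxygen syn to the allylic 1β-OH to give 13-O-trimethylsilyl-GA93 F5; the masked 13-OH cannot direct attack on the 16-ene. AcOH/THF/H2O removes the silyl ether and gives 7.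

**Step 2.** Iodide displacement may be sluggish, or the diene diacid may be hard to isolate cleanly. The fallback sets out from 2 and comes back at 4. Sodium benzenesulfinate in DMF displaces the mesylate (syn-SN2′) to give the allylic sulfone 1β-phenylsulfonyl-GA5 F6, a β-acyloxy sulfone. Julia-type reductive elimination with Na(Hg)/Na2HPO4 in MeOH–THF at −20 °C expels the C19 carboxylate and benzenesulfinate and, after acidification, gives 4.

**Step 1.** The free 7-acid may be activated by MsCl, or chloride may attack the allylic mesylate. The fallback sets out from 1 and comes back at 4. Phenacyl bromide/KHCO3/DMF gives GA3 7-phenacyl ester F7. MsCl/pyridine then gives its 3-O-mesylate, GA3 7-phenacyl ester 3-O-methanesulfonate F8, with no free acid present. NaI followed by Zn/AcOH in DMF converts F8 through 1β-iodo-GA5 7-phenacyl ester F9 into 4, the zinc cleaving the phenacyl ester in the same operation.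

## Further compounds

F1 | step 3 | tris(trimethylsilyl) derivative of 4 (13-O-TMS, 7- and 19-TMS esters) | C=C1C[C@]23C[C@@]1(O[Si](C)(C)C)CC[C@H]2C1=CC=C[C@@](C)(C(=O)O[Si](C)(C)C)[C@H]1[C@@H]3C(=O)O[Si](C)(C)C
F2 | step 3 | 13-O-trimethylsilyl diene diacid | C=C1C[C@]23C[C@@]1(O[Si](C)(C)C)CC[C@H]2C1=CC=C[C@@](C)(C(=O)O)[C@H]1[C@@H]3C(=O)O
F3 | step 3 | 13-O-trimethylsilyl 1β,10β-epoxy-2-ene diacid | C=C1C[C@]23C[C@@]1(O[Si](C)(C)C)CC[C@H]2[C@]12O[C@@H]2C=C[C@@](C)(C(=O)O)[C@H]1[C@@H]3C(=O)O
F4 | step 3 | 13-O-trimethylsilyl-1β-hydroxy-GA5 | C=C1C[C@]23C[C@@]1(O[Si](C)(C)C)CC[C@H]2[C@@]12OC(=O)[C@@](C)([C@H]1[C@@H]3C(=O)O)C=C[C@H]2O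
F5 | step 3 | 13-O-trimethylsilyl-GA93 | C=C1C[C@]23C[C@@]1(O[Si](C)(C)C)CC[C@H]2[C@@]12OC(=O)[C@@](C)([C@H]1[C@@H]3C(=O)O)[C@H]1O[C@H]1[C@H]2O
F6 | step 2 | 1β-phenylsulfonyl-GA5 | C=C1C[C@]23C[C@@]1(O)CC[C@H]2[C@@]12OC(=O)[C@@](C)([C@H]1[C@@H]3C(=O)O)C=C[C@H]2S(=O)(=O)c1ccccc1
F7 | step 1 | GA3 7-phenacyl ester | C=C1C[C@]23C[C@@]1(O)CC[C@H]2[C@@]12OC(=O)[C@@](C)([C@H]1[C@@H]3C(=O)OCC(=O)c1ccccc1)[C@@H](O)C=C2
F8 | step 1 | GA3 7-phenacyl ester 3-O-methanesulfonate | C=C1C[C@]23C[C@@]1(O)CC[C@H]2[C@@]12OC(=O)[C@@](C)([C@H]1[C@@H]3C(=O)OCC(=O)c1ccccc1)[C@@H](OS(C)(=O)=O)C=C2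
F9 | step 1 | 1β-iodo-GA5 7-phenacyl ester | C=C1C[C@]23C[C@@]1(O)CC[C@H]2[C@@]12OC(=O)[C@@](C)([C@H]1[C@@H]3C(=O)OCC(=O)c1ccccc1)C=C[C@H]2I
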